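# Betaethrin A by pyranone unravelling and triketide aldol folding: a seven-step proposal

## Compound numbering used throughout

- **1** chelidonic acid (4-oxo-4H-pyran-2,6-dicarboxylic acid)
- **2** diethyl 4-oxo-4H-pyran-2,6-dicarboxylate
- **3** ethyl 6-(hydroxymethyl)-4-oxo-4H-pyran-2-carboxylate
- **4** methyl 2,6-dihydroxy-4-methylbenzoate
- **5** ethyl 6-{[3-hydroxy-2-(methoxycarbonyl)-5-methylphenoxy]methyl}-4-oxo-4H-pyran-2-carboxylate
- **6** 7-[3-hydroxy-2-(methoxycarbonyl)-5-methylphenoxy]-2,4,6-trioxoheptanoic acid (formed in the flask, not isolated)
- **7** 3,5-dihydroxy-2-[3-hydroxy-2-(methoxycarbonyl)-5-methylphenoxy]benzoic acid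
- **8** methyl 2-[2,4-dihydroxy-6-(hydroxymethyl)phenoxy]-6-hydroxy-4-methylbenzoate
- **9** methyl 2-hydroxy-6-[2-hydroxy-6-(hydroxymethyl)-4-methoxyphenoxy]-4-methylbenzoate
- **10** betaethrin A, methyl 2-[2-(acetoxymethyl)-6-hydroxy-4-methoxyphenoxy]-6-hydroxy-4-methylbenzoate

Atom labels: ring A (the benzoate ring) is C1 (bears CO2Me), C2 (OH), C4 (CH3), C6 (ether oxygen). Ring B is C1′ (ether oxygen), C2′ (OH), C4′ (OMe), C6′ (CH2OAc). The open chain of 6 is numbered from the acid carbon (chain C1) to the aryloxymethyl carbon (chain C7).

## Analysis of the target

Betaethrin A (10) is an achiral diaryl ether: two benzene rings joined through one oxygen, with no further ring and no stereocentre. Ring A is a methyl benzoate whose ester at C1 is flanked by a chelated hydroxyl at C2 and the ether oxygen at C6, with a methyl group at C4. Ring B carries the ether oxygen at C1′, a free hydroxyl at C2′, a methoxy group at C4′ and an acetoxymethyl group at C6′. Nothing has to be related stereochemically, since the ether axis, although flanked by three ortho substituents, is not expected to be configurationally stable. The sensitive groups are the benzylic acetate (labile to base and nucleophiles, and an acyl donor towards phenoxides), the two free phenols, and the ring A ester, which the C2′ phenoxide could reach to form a seven-membered depsidone-type lactone. The synthesis is hard for two reasons. First, the C6–O–C1′ ether is tri-ortho-substituted and both rings are electron-rich, the worst case for copper-mediated or SNAr ether formation. Second, four similar oxygen functions (three phenolic, one benzylic) must finish as OH, OH, OMe and OAc. The strategy rests on ring B: oxygen at C2′ and C4′, hydrogen at C3′ and C5′ and a one-carbon substituent at C6′ form the pattern of a folded 2,4,6-triketo chain. In that chain C1′ is the nucleophilic terminus and C6′ a former keto carbon, and because C1′ is also the carbon bound to the ring A oxygen, the hindered diaryl ether can travel as an unhindered ArO–CH2 group until ring B is closed.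

## Retrosynthetic reasoning

**10 to 9.** The O–acyl bond of the benzylic acetate is cut first. This ester is the most labile group in the molecule and would not survive the basic or reducing steps before it, so it is introduced last. The forward reaction has to acylate one primary hydroxyl next to two free phenols, so it calls for an acyl-transfer catalyst that discriminates aliphatic from phenolic OH, not for a more reactive acylating agent.

**9 to 8.** The O–CH3 bond at C4′ is cut next. Ring B of 8 holds two phenols: the one at C4′ has hydrogen on both sides, while the one at C2′ sits beside the twisted aryloxy group. The ring A phenol is locked in a hydrogen bond to its ester. The forward step must alkylate the C4′ oxygen only. This is the price of the short front end, because the ring-forming step delivers both ring B oxygens as free hydroxyls.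

**8 to 7.** The C6′ hydroxymethyl group is taken back to a carboxylic acid. The acid is what the ring-forming step produces. An acid beside an ester is the one pair of carboxyl derivatives that an electrophilic hydride source distinguishes cleanly, so the ring A ester needs no protection.

**7 to 5 through 6.** The C1′–C6′ bond of ring B is cut and the two phenolic carbons are returned to the keto level. This unfolds the ring into the triketo acid 6, in which chain C7 (the future C1′) is an ArO–CH2 group and chain C2 (the future C6′) is the keto group of an alpha-keto acid. Chain 6 is not made as such; it is stored as the 4-pyranone 5, whose ring oxygen masks the two outer carbonyls as enol ethers. The cut is placed here because it removes the diaryl ether problem: the ether oxygen of 5 is attached to an sp3 carbon, and that carbon becomes aromatic only on folding. The forward reaction must open the pyranone, form one C–C bond by aldol addition and aromatise by dehydration and enolisation, with no change of oxidation level and without touching the ring A ester.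

**5 to 3 and 4.** The O–CH2 bond is cut, giving the hydroxymethyl pyranone 3 and the symmetrical diphenol 4. The forward step is a primary-carbon etherification of an acidic phenol. The symmetry of 4 means either hydroxyl gives the same product, and the first alkylation leaves the second hydroxyl chelated and more hindered, which favours the mono-ether.

**3 to 2 to 1.** The hydroxymethyl group of 3 is taken back to an ester, giving the symmetrical diester 2 and then the commercial diacid 1. The forward sequence is an esterification and a desymmetrising half-reduction. The other carboxyl carbon of 1 is kept at the acid oxidation level because it becomes C6′ with its extra carbon.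

## Alternatives that were turned down

**Alternative 1:** Ring A is built last, around the ether. Bonds C1–C2 and C5–C6 of the benzoate ring are cut, leaving an alkynoate that already carries ring B on oxygen, methyl 3-{2-[(tert-butyldimethylsilyloxy)methyl]-4-methoxy-6-(methoxymethoxy)phenoxy}prop-2-ynoate (A1), and the ketene-acetal diene 1,1-bis(trimethylsilyloxy)-3-methylbuta-1,3-diene (A2). The forward key step is a thermal (4+2) cycloaddition followed by loss of one silyloxy group, giving methyl 2-{2-[(tert-butyldimethylsilyloxy)methyl]-4-methoxy-6-(methoxymethoxy)phenoxy}-6-hydroxy-4-methylbenzoate (A3).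
- For: the regiochemistry follows from matched polarisation (the nucleophilic diene terminus meets the alkyne carbon beta to the ester), and the ring A hydroxyl, methyl and ester arrive in one step. Ring B enters with its C4′ methyl ether already set, so this route is stronger than the chosen one on differentiating the ring B oxygens.
- Against: A1 is a push–pull alkyne whose donor oxygen lowers its dienophilicity. It must be made from a 2,6-disubstituted, three-way protected ring B phenol that needs its own multistep synthesis. A2 is hydrolytically fragile. A3 still needs two deprotections and the acetylation.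
- Comparison: the route is longer and puts much of its risk into making A1. The chosen strategy offers instead a precursor reached in three steps from two bought compounds.

**Alternative 2:** The diaryl ether bond O–C6 and the C1–C(ester) bond are cut together. The forward key step releases an aryne from 3-(methoxymethoxy)-5-methyl-2-(trimethylsilyl)phenyl trifluoromethanesulfonate (A4) with a fluoride source. The aryne inserts into the aryl O–C(acyl) bond of 4-methoxy-2-(methoxymethoxy)-6-[(methoxymethoxy)methyl]phenyl methyl carbonate (A5), giving methyl 2-(methoxymethoxy)-6-{2-(methoxymethoxy)-4-methoxy-6-[(methoxymethoxy)methyl]phenoxy}-4-methylbenzoate (A6).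
- For: this is the most convergent plan, forming the hindered ether and placing the ester between two oxygens in one operation. The alkoxy group on the aryne should direct the oxygen nucleophile to the distal carbon. The C4′ methyl ether is again fixed from the start, a point on which it beats the chosen route.
- Against: a carbonate oxygen on a 2,6-disubstituted ring is a weak, hindered nucleophile. Fluoride can cleave A5 to a phenoxide that arylates without acyl transfer, which would give an ether lacking the ester. Both A4 and A5 are multistep compounds. A6 then needs three acid-labile groups removed and a selective acetylation.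
- Comparison: its key step is at least as unproven as the one chosen, but failure would cost two long fragment syntheses. The chosen route risks three steps of cheap material.

**Alternative 3:** Ring B is assembled by a photo-Wolff vinylketene benzannulation. Four ring B bonds are cut (C5′–C6′, C2′–C3′, C4′–C5′, C1′–C2′), leading to the diazo enone methyl 2-acetoxy-6-{[(1E)-2-(acetoxymethyl)-4-diazo-3-oxobut-1-en-1-yl]oxy}-4-methylbenzoate (A7) and methoxyethyne (A8). On irradiation, Wolff rearrangement of A7 gives a vinylketene, which adds A8. Four-electron ring opening and six-electron closure then give methyl 2-acetoxy-6-[2-(acetoxymethyl)-6-hydroxy-4-methoxyphenoxy]-4-methylbenzoate (A9).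
- For: the alkyne delivers the C4′ methoxy group, the ketene carbon becomes the free C2′ phenol, and the acetoxymethyl group is already present. A9 is one aryl-acetate cleavage from 10. On oxygen differentiation this is the strongest of the four plans and clearly better than the chosen one.
- Against: A7 combines a beta-aryloxy enone (a vinylogous ester open to addition–elimination), an allylic acetate prone to SN2′ loss and a diazo ketone, so its preparation is several delicate steps. A8 is volatile and polymerises readily. The aryl ester and aryl vinyl ether chromophores can undergo photo-Fries-type side reactions under the irradiation.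
- Comparison: the weight of the risk lies in reaching and handling the precursor, whereas the chosen route keeps it in the ring-forming step. The chosen strategy accepts a late regioselective methylation in exchange for robust, inexpensive early chemistry.

Key step: step 4

Remark on the chemistry: 10 has no stereocentre, the tri-ortho-substituted ether axis is assumed to rotate freely at room temperature, and 1 and 4 are taken as purchasable.

## Route

Step 1
Reactants: 1 chelidonic acid
Product: 2 diethyl 4-oxo-4H-pyran-2,6-dicarboxylate
Conditions: EtOH, H2SO4 (cat.), reflux
Reagents that add atoms: ethanol, CCO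
Why: Fischer esterification driven by excess ethanol; the 4-pyranone ring is stable to acid, and ethyl esters match the ethanol used as solvent in the next step.

Step 2
Reactants: 2 diethyl 4-oxo-4H-pyran-2,6-dicarboxylate
Product: 3 ethyl 6-(hydroxymethyl)-4-oxo-4H-pyran-2-carboxylate
Conditions: NaBH4 (0.6 equiv), EtOH, −10 to 0 °C; AcOH quench
Reagents that add atoms: none
Why: Chemoselective borohydride reduction of an activated heteroaryl ester, as in the half-reduction of pyridine-2,6-dicarboxylates; limiting hydride at low temperature should stop at the mono-alcohol because loss of one acceptor group makes the remaining ester less electrophilic, and the pyranone carbonyl is a vinylogous ester that borohydride does not reduce.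

Step 3
Reactants: 3 ethyl 6-(hydroxymethyl)-4-oxo-4H-pyran-2-carboxylate; 4 methyl 2,6-dihydroxy-4-methylbenzoate
Product: 5 ethyl 6-{[3-hydroxy-2-(methoxycarbonyl)-5-methylphenoxy]methyl}-4-oxo-4H-pyran-2-carboxylate
Conditions: PPh3, DIAD, THF, 0 °C to rt (4 in 1.5-fold excess)
Reagents that add atoms: none
Why: Mitsunobu etherification of a primary alcohol with a phenol acidic enough to protonate the betaine; after the first alkylation the remaining hydroxyl of 4 is hydrogen-bonded to the ester and more hindered, and 4 is in excess, so the mono-ether should dominate.

Step 4
Reactants: 5 ethyl 6-{[3-hydroxy-2-(methoxycarbonyl)-5-methylphenoxy]methyl}-4-oxo-4H-pyran-2-carboxylate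
Product: 7 3,5-dihydroxy-2-[3-hydroxy-2-(methoxycarbonyl)-5-methylphenoxy]benzoic acid, via open-chain triketo acid 6 (not isolated)
Conditions: Ba(OH)2·8H2O (6 equiv), degassed H2O–THF, argon, 0 °C to 45 °C; then 1 M HCl to pH 2, 0 °C
Reagents that add atoms: barium hydroxide, [Ba+2].[OH-].[OH-]; water, O
Why: Proposed new method: hydroxide saponifies the activated ethyl ester and adds in conjugate fashion to the pyranone, whose hemiketal opens by retro-oxa-Michael cleavage to the barium-chelated enolate of triketo acid 6; deprotonation of chain C7, the methylene that bears the aryloxy group, gives an enolate that attacks the chain C2 keto group of the alpha-keto carboxylate, and dehydration followed by enolisation of the chain C4 and C6 carbonyls gives the resorcylic acid with no change of oxidation level. The closest known reactions are the base-induced opening of 2,6-dialkyl-4-pyranones to 1,3,5-triketones with aldol closure to resorcinols (orcinol from 2,6-dimethyl-4-pyranone) and the folding of triketo acids to resorcylic acids; new here is a chain end that carries an aryloxy group, so that an alkyl aryl ether carbon becomes aromatic carbon C1′ of a diaryl ether. Ring B closes by a 6-(enolendo)-exo-trig aldol that forms the C1′–C6′ bond. No stereocentre is created. The step needs regioselective folding and survival of the ring A ester: chain C7 is the only carbanion that reaches a carbonyl through a six-membered transition state and chain C2 is the only acceptor so placed, while the competing 5-exo Dieckmann attack of the same carbanion on the ring A ester and the saponification of that ester are both held back because it is doubly ortho-substituted and conjugated with the ring A phenoxide in aqueous base. The aryloxy group raises the acidity of chain C7 and the alpha-keto carboxylate is a better acceptor than the plain ketone of the classical cases, which should favour closure over retro-Claisen loss of the oxalyl unit. The carboxyl group of 7 is meta to both ring B hydroxyls, so acidification should not cause decarboxylation.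

Step 5
Reactants: 7 3,5-dihydroxy-2-[3-hydroxy-2-(methoxycarbonyl)-5-methylphenoxy]benzoic acid
Product: 8 methyl 2-[2,4-dihydroxy-6-(hydroxymethyl)phenoxy]-6-hydroxy-4-methylbenzoate
Conditions: BH3·SMe2 (6 equiv), THF, 0 °C to rt; MeOH quench, aqueous work-up
Reagents that add atoms: none
Why: Borane reduction of a carboxylic acid through its acyloxyborane, which is much faster than ester reduction; the phenols only consume hydride as aryloxyboranes (hence the excess), the ring A ester is doubly ortho-substituted, and the acid is meta to both ring B hydroxyls, so over-reduction through a quinone methide is not possible.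

Step 6
Reactants: 8 methyl 2-[2,4-dihydroxy-6-(hydroxymethyl)phenoxy]-6-hydroxy-4-methylbenzoate
Product: 9 methyl 2-hydroxy-6-[2-hydroxy-6-(hydroxymethyl)-4-methoxyphenoxy]-4-methylbenzoate
Conditions: Cs2CO3 (2.2 equiv), MeI (1.0 equiv, slow addition), DMF, 0 °C
Reagents that add atoms: iodomethane, CI
Why: Williamson methylation with both ring B phenols deprotonated and iodomethane limiting, so that the outcome reflects the relative rates of the two phenoxides and not their populations; the C4′ phenoxide has hydrogen on both sides and is the more basic, the C2′ phenoxide lies beside the twisted aryloxy group, and the ring A hydroxyl is chelated to its ester, so the C4′ oxygen should be alkylated first.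

Step 7
Reactants: 9 methyl 2-hydroxy-6-[2-hydroxy-6-(hydroxymethyl)-4-methoxyphenoxy]-4-methylbenzoate
Product: 10 betaethrin A, methyl 2-[2-(acetoxymethyl)-6-hydroxy-4-methoxyphenoxy]-6-hydroxy-4-methylbenzoate
Conditions: immobilised Candida antarctica lipase B, vinyl acetate, MTBE, 35 °C
Reagents that add atoms: vinyl acetate, C=COC(C)=O
Why: Lipase-catalysed transesterification with an enol ester, which acylates primary aliphatic hydroxyls but not phenols and is made irreversible by tautomerisation of the released enol to acetaldehyde; the neutral medium leaves the phenols, the ring A ester and the new acetate untouched.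

## Compound list

1 | chelidonic acid (4-oxo-4H-pyran-2,6-dicarboxylic acid) | O=C(O)c1cc(=O)cc(C(=O)O)o1 | starting material
2 | diethyl 4-oxo-4H-pyran-2,6-dicarboxylate | CCOC(=O)c1cc(=O)cc(C(=O)OCC)o1 | intermediate
3 | ethyl 6-(hydroxymethyl)-4-oxo-4H-pyran-2-carboxylate | CCOC(=O)c1cc(=O)cc(CO)o1 | intermediate
4 | methyl 2,6-dihydroxy-4-methylbenzoate | COC(=O)c1c(O)cc(C)cc1O | starting material
5 | ethyl 6-{[3-hydroxy-2-(methoxycarbonyl)-5-methylphenoxy]methyl}-4-oxo-4H-pyran-2-carboxylate | CCOC(=O)c1cc(=O)cc(COc2cc(C)cc(O)c2C(=O)OC)o1 | intermediate
6 | 7-[3-hydroxy-2-(methoxycarbonyl)-5-methylphenoxy]-2,4,6-trioxoheptanoic acid (formed in the flask, not isolated) | COC(=O)c1c(O)cc(C)cc1OCC(=O)CC(=O)CC(=O)C(=O)O | intermediate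
7 | 3,5-dihydroxy-2-[3-hydroxy-2-(methoxycarbonyl)-5-methylphenoxy]benzoic acid | COC(=O)c1c(O)cc(C)cc1Oc1c(O)cc(O)cc1C(=O)O | intermediate
8 | methyl 2-[2,4-dihydroxy-6-(hydroxymethyl)phenoxy]-6-hydroxy-4-methylbenzoate | COC(=O)c1c(O)cc(C)cc1Oc1c(O)cc(O)cc1CO | intermediate
9 | methyl 2-hydroxy-6-[2-hydroxy-6-(hydroxymethyl)-4-methoxyphenoxy]-4-methylbenzoate | COC(=O)c1c(O)cc(C)cc1Oc1c(O)cc(OC)cc1CO | intermediate
10 | betaethrin A, methyl 2-[2-(acetoxymethyl)-6-hydroxy-4-methoxyphenoxy]-6-hydroxy-4-methylbenzoate | COC(=O)c1c(O)cc(C)cc1Oc1c(O)cc(OC)cc1COC(C)=O | target

## Step count and least certain steps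

Total: 7 steps. Longest linear sequence: 7 steps (1 to 10); 4 enters as bought in step 3.

**Step 4, the key step, which carries the proposed new method.**
- Most likely failure: fragmentation of the opened chain by retro-Claisen cleavage (loss of the oxalyl unit) before the slower aldol closure can occur, because the terminal methylene is far less acidic than the two doubly activated ones and must compete for the base.
- Further possible failures: Dieckmann-type closure of the same carbanion onto the ring A ester, saponification of that ester, reclosure of unfolded chain to a pyranone on acidification, and air oxidation of the electron-rich polyphenolate.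
- Fallback (known chemistry): it sets out from 4 and makes the ether directly. Copper-catalysed Ullmann coupling of excess 4 with purchased 2-bromo-3,5-dimethoxybenzaldehyde (COc1cc(OC)c(Br)c(C=O)c1) under CuI, picolinic acid, K3PO4, DMSO, 90 °C should give methyl 2-(2-formyl-4,6-dimethoxyphenoxy)-6-hydroxy-4-methylbenzoate F1. Exhaustive ether cleavage with BBr3 in CH2Cl2 at −78 to 0 °C should give methyl 2-(2-formyl-4,6-dihydroxyphenoxy)-6-hydroxy-4-methylbenzoate F2. NaBH4 in MeOH at 0 °C then reduces the aldehyde, and the route is rejoined at 8. The coupling of two hindered partners is expected to be inefficient, which is why it is held in reserve.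

**Step 6.**
- Most likely failure: poor site selectivity between the C2′ and C4′ phenols, with some double methylation. The steric difference is only that of one ortho aryloxy group and the two acidities are close.
- Fallback: it sets out from 8 and uses a bulky silyl group to amplify the steric difference. TBDPSCl (2.1 equiv) with imidazole in DMF should silylate the primary alcohol and the unhindered C4′ phenol, giving methyl 2-{4-[(tert-butyldiphenylsilyl)oxy]-2-{[(tert-butyldiphenylsilyl)oxy]methyl}-6-hydroxyphenoxy}-6-hydroxy-4-methylbenzoate F3. MOMCl and iPr2NEt in CH2Cl2 then cap the C2′ phenol as methyl 2-{4-[(tert-butyldiphenylsilyl)oxy]-2-{[(tert-butyldiphenylsilyl)oxy]methyl}-6-(methoxymethoxy)phenoxy}-6-hydroxy-4-methylbenzoate F4. TBAF in THF removes both silyl groups to give methyl 2-hydroxy-6-[4-hydroxy-2-(hydroxymethyl)-6-(methoxymethoxy)phenoxy]-4-methylbenzoate F5. MeI and K2CO3 in acetone methylate the only non-chelated phenol, giving methyl 2-hydroxy-6-[2-(hydroxymethyl)-4-methoxy-6-(methoxymethoxy)phenoxy]-4-methylbenzoate F6. Dilute HCl in MeOH removes the acetal, and the route is rejoined at 9.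

**Step 5.**
- Most likely failure: partial reduction of the ring A ester by hydride delivered from the neighbouring aryloxyborane, or stalling through insoluble borate complexes of the triphenol.
- Fallback: it sets out from 7. Fischer esterification (MeOH, H2SO4 cat., reflux) should give methyl 3,5-dihydroxy-2-[3-hydroxy-2-(methoxycarbonyl)-5-methylphenoxy]benzoate F7. LiBH4 in THF–MeOH at 0 °C to rt should then reduce the ring B ester, leaving the ring A ester, which is conjugated with its lithium phenoxide and doubly ortho-substituted. The route is rejoined at 8.

**Step 7.**
- Most likely failure: slow or incomplete enzymatic acyl transfer, because the benzylic alcohol sits ortho to the bulky aryloxy group.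
- Fallback: it sets out from 9. Peracetylation (Ac2O, pyridine, DMAP) should give methyl 2-acetoxy-6-[2-acetoxy-6-(acetoxymethyl)-4-methoxyphenoxy]-4-methylbenzoate F8. Selective aminolysis of the two aryl acetates with pyrrolidine in CH2Cl2 at 0 °C, which cleaves aryl esters far faster than alkyl esters, rejoins the route at 10.

**Step 2.**
- Most likely failure: over-reduction to the diol or hydride addition to the electron-poor ring, since the desymmetrisation rests only on stoichiometry and temperature.
- Fallback: it sets out from 2. Monosaponification (KOH, 1.0 equiv, EtOH, 0 °C) should give 6-(ethoxycarbonyl)-4-oxo-4H-pyran-2-carboxylic acid F9. Its acid group is then reduced in the presence of the ester with BH3·SMe2 in THF at 0 °C, rejoining the route at 3.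

## Further compounds

F1 | step 4 | methyl 2-(2-formyl-4,6-dimethoxyphenoxy)-6-hydroxy-4-methylbenzoate | COC(=O)c1c(O)cc(C)cc1Oc1c(OC)cc(OC)cc1C=O
F2 | step 4 | methyl 2-(2-formyl-4,6-dihydroxyphenoxy)-6-hydroxy-4-methylbenzoate | COC(=O)c1c(O)cc(C)cc1Oc1c(O)cc(O)cc1C=O
F3 | step 6 | methyl 2-{4-[(tert-butyldiphenylsilyl)oxy]-2-{[(tert-butyldiphenylsilyl)oxy]methyl}-6-hydroxyphenoxy}-6-hydroxy-4-methylbenzoate | COC(=O)c1c(O)cc(C)cc1Oc1c(O)cc(O[Si](c2ccccc2)(c2ccccc2)C(C)(C)C)cc1CO[Si](c1ccccc1)(c1ccccc1)C(C)(C)C
F4 | step 6 | methyl 2-{4-[(tert-butyldiphenylsilyl)oxy]-2-{[(tert-butyldiphenylsilyl)oxy]methyl}-6-(methoxymethoxy)phenoxy}-6-hydroxy-4-methylbenzoate | COC(=O)c1c(O)cc(C)cc1Oc1c(OCOC)cc(O[Si](c2ccccc2)(c2ccccc2)C(C)(C)C)cc1CO[Si](c1ccccc1)(c1ccccc1)C(C)(C)C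
F5 | step 6 | methyl 2-hydroxy-6-[4-hydroxy-2-(hydroxymethyl)-6-(methoxymethoxy)phenoxy]-4-methylbenzoate | COC(=O)c1c(O)cc(C)cc1Oc1c(OCOC)cc(O)cc1CO
F6 | step 6 | methyl 2-hydroxy-6-[2-(hydroxymethyl)-4-methoxy-6-(methoxymethoxy)phenoxy]-4-methylbenzoate | COC(=O)c1c(O)cc(C)cc1Oc1c(OCOC)cc(OC)cc1CO
F7 | step 5 | methyl 3,5-dihydroxy-2-[3-hydroxy-2-(methoxycarbonyl)-5-methylphenoxy]benzoate | COC(=O)c1c(O)cc(C)cc1Oc1c(O)cc(O)cc1C(=O)OC
F8 | step 7 | methyl 2-acetoxy-6-[2-acetoxy-6-(acetoxymethyl)-4-methoxyphenoxy]-4-methylbenzoate | COC(=O)c1c(OC(C)=O)cc(C)cc1Oc1c(OC(C)=O)cc(OC)cc1COC(C)=O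
F9 | step 2 | 6-(ethoxycarbonyl)-4-oxo-4H-pyran-2-carboxylic acid | CCOC(=O)c1cc(=O)cc(C(=O)O)o1
A1 | alternative 1 | methyl 3-{2-[(tert-butyldimethylsilyloxy)methyl]-4-methoxy-6-(methoxymethoxy)phenoxy}prop-2-ynoate | COC(=O)C#COc1c(OCOC)cc(OC)cc1CO[Si](C)(C)C(C)(C)C
A2 | alternative 1 | 1,1-bis(trimethylsilyloxy)-3-methylbuta-1,3-diene | C=C(C)C=C(O[Si](C)(C)C)O[Si](C)(C)C
A3 | alternative 1 | methyl 2-{2-[(tert-butyldimethylsilyloxy)methyl]-4-methoxy-6-(methoxymethoxy)phenoxy}-6-hydroxy-4-methylbenzoate | COC(=O)c1c(O)cc(C)cc1Oc1c(OCOC)cc(OC)cc1CO[Si](C)(C)C(C)(C)C
A4 | alternative 2 | 3-(methoxymethoxy)-5-methyl-2-(trimethylsilyl)phenyl trifluoromethanesulfonate | COCOc1cc(C)cc(OS(=O)(=O)C(F)(F)F)c1[Si](C)(C)C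
A5 | alternative 2 | 4-methoxy-2-(methoxymethoxy)-6-[(methoxymethoxy)methyl]phenyl methyl carbonate | COC(=O)Oc1c(OCOC)cc(OC)cc1COCOC
A6 | alternative 2 | methyl 2-(methoxymethoxy)-6-{2-(methoxymethoxy)-4-methoxy-6-[(methoxymethoxy)methyl]phenoxy}-4-methylbenzoate | COC(=O)c1c(OCOC)cc(C)cc1Oc1c(OCOC)cc(OC)cc1COCOC
A7 | alternative 3 | methyl 2-acetoxy-6-{[(1E)-2-(acetoxymethyl)-4-diazo-3-oxobut-1-en-1-yl]oxy}-4-methylbenzoate | COC(=O)c1c(OC(C)=O)cc(C)cc1O/C=C(\COC(C)=O)C(=O)C=[N+]=[N-]
A8 | alternative 3 | methoxyethyne | COC#C
A9 | alternative 3 | methyl 2-acetoxy-6-[2-(acetoxymethyl)-6-hydroxy-4-methoxyphenoxy]-4-methylbenzoate | COC(=O)c1c(OC(C)=O)cc(C)cc1Oc1c(O)cc(OC)cc1COC(C)=O
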